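**Plan**
Retrosynthesis: the C3 benzoate and the C8 methyl ether are taken off first. Ring C is then opened at O1–C8a, the side chain is cut at C3–O and at C2–C3, and the acetyl group is cut from ring A at C4–C4a.
Forward: ring A (methoxyhydroquinone) is acetylated, joined to the ring B ester through C2–C3 and oxygenated at C3. Ring C closes last through O1–C8a; C8 methylation and debenzoylation finish the target.
Enabling feature: the C5 and C8 oxygens of ring A are para, so ring A can be carried as an acyl hydroquinone. Its quinone is electrophilic at C8a, the ring carbon next to C4a, where the enol oxygen of the side-chain 1,3-diketone (the future O1) can add.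
Stereochemistry: the target is achiral; the one racemic, enolisable centre of 7 and 8 becomes the sp2 carbon C3 in step 6.

Key step: step 6

Remark: flavone numbering (O1, C2, C3, C4, C4a, C5–C8, C8a; ring A = C4a–C8a, ring C = pyranone, ring B = trimethoxyphenyl) is used for the open-chain precursors as well. Compounds 7 and 8 are racemic and may sit partly in enol or cyclic hemiketal forms, which does not affect the route.

**Step 1**
Reactants: 1 methoxyhydroquinone (2-methoxybenzene-1,4-diol)
Product: 2 1-(2,5-dihydroxy-4-methoxyphenyl)ethanone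
Conditions: AcOH, BF3·OEt2, 90 °C; aqueous work-up
Reagents that add atoms: acetic acid, CC(=O)O
Why: Boron trifluoride-mediated Friedel–Crafts acylation should go to the ring position para to the methoxy group and ortho to a hydroxyl, the most activated site, and the chelated ortho-hydroxy ketone resists a second acylation.

**Step 2**
Reactants: 2 1-(2,5-dihydroxy-4-methoxyphenyl)ethanone
Product: 3 1-[2,5-bis(benzyloxy)-4-methoxyphenyl]ethanone
Conditions: BnBr (2.5 equiv.), K2CO3, DMF, 70 °C
Reagents that add atoms: benzyl bromide, BrCc1ccccc1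
Why: Williamson ether synthesis in warm DMF should alkylate both phenols, including the chelated one ortho to the ketone, and benzyl ethers withstand the two enolate steps that follow.

**Step 3**
Reactants: 3 1-[2,5-bis(benzyloxy)-4-methoxyphenyl]ethanone; 4 methyl 3,4,5-trimethoxybenzoate
Product: 5 1-[2,5-bis(benzyloxy)-4-methoxyphenyl]-3-(3,4,5-trimethoxyphenyl)propane-1,3-dione
Conditions: NaH (2.5 equiv.), THF, reflux; then dil. HCl
Reagents that add atoms: none
Why: Crossed Claisen condensation of the methyl ketone enolate with a non-enolisable aryl ester should form the C2–C3 bond, driven by deprotonation of the 1,3-diketone.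

**Step 4**
Reactants: 5 1-[2,5-bis(benzyloxy)-4-methoxyphenyl]-3-(3,4,5-trimethoxyphenyl)propane-1,3-dione; 6 dibenzoyl peroxide
Product: 7 1-[2,5-bis(benzyloxy)-4-methoxyphenyl]-1,3-dioxo-3-(3,4,5-trimethoxyphenyl)propan-2-yl benzoate (racemic)
Conditions: NaH (1.1 equiv.), THF, 0 °C; then 6, 0 °C to rt; dil. HCl
Reagents that add atoms: dibenzoyl peroxide 6, O=C(OOC(=O)c1ccccc1)c1ccccc1
Why: Electrophilic α-benzoyloxylation of a β-diketone enolate by a diacyl peroxide (carbon attack on the peroxide oxygen) should install the C3 oxygen as its benzoate; the new centre is racemic and is erased in step 6.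

**Step 5**
Reactants: 7 1-[2,5-bis(benzyloxy)-4-methoxyphenyl]-1,3-dioxo-3-(3,4,5-trimethoxyphenyl)propan-2-yl benzoate
Product: 8 1-(2,5-dihydroxy-4-methoxyphenyl)-1,3-dioxo-3-(3,4,5-trimethoxyphenyl)propan-2-yl benzoate (racemic)
Conditions: H2 (1 atm), 10% Pd/C, EtOAc, rt; filtered and concentrated under Ar, used at once
Reagents that add atoms: none
Why: Catalytic hydrogenolysis of the two aryl benzyl ethers in neutral ethyl acetate should free the hydroquinone without touching the benzoate or the diaryl diketone and without acid that would cyclodehydrate the ortho-hydroxy diketone.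

**Step 6**
Reactants: 8 1-(2,5-dihydroxy-4-methoxyphenyl)-1,3-dioxo-3-(3,4,5-trimethoxyphenyl)propan-2-yl benzoate
Product: 10 5,8-dihydroxy-7-methoxy-4-oxo-2-(3,4,5-trimethoxyphenyl)-4H-chromen-3-yl benzoate, via acylquinone 9 (not isolated)
Conditions: graphite anode, Pt cathode, divided cell, controlled potential at the first anodic wave, 2.0 F/mol, MeCN/aq. NaH2PO4–Na2HPO4 buffer (pH 7) 1:1, rt, Ar
Reagents that add atoms: none
Why: Proposed new method: anodic loss of two electrons and two protons from hydroquinone 8 should give acylquinone 9, in which the ring CH next to the acyl-bearing carbon (future C8a) is the β-carbon of both the ring enone ending in the future C5 carbonyl and the exocyclic ketone; the enol(ate) oxygen on the carbon that carries ring B adds there and tautomerisation of the adduct restores ring A as the 5,8-hydroquinone 10. The closest known reaction types are the anodic oxidation of hydroquinones and catechols with in-cell Michael addition of 1,3-dicarbonyl compounds and the oxidative closure of 2-hydroxyaryl 2,5-dihydroxyphenyl ketones to xanthones through an aroylquinone; new here is a tethered diketone enol oxygen as the nucleophile. Ring C closes in a 6-endo-trig oxa-Michael mode through the O1–C8a bond. No stereocentre is formed and the racemic centre of 8 becomes the sp2 carbon C3. The step needs oxygen rather than carbon attack and C8a rather than C6 attack: closure through the benzoyloxy-bearing carbon would give a four-membered ring, and C6 is the electron-rich β-carbon of the methoxy enone and out of reach of the tether. The neutral buffer holds back acid cyclodehydration through the C5 hydroxyl, and stopping at 2 F/mol lets any over-oxidised flavone-5,8-quinone be reduced back by unreacted 8.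

**Step 7**
Reactants: 10 5,8-dihydroxy-7-methoxy-4-oxo-2-(3,4,5-trimethoxyphenyl)-4H-chromen-3-yl benzoate
Product: 11 5-hydroxy-7,8-dimethoxy-4-oxo-2-(3,4,5-trimethoxyphenyl)-4H-chromen-3-yl benzoate
Conditions: MeI (1.1 equiv.), K2CO3 (1.2 equiv.), acetone, rt, Ar
Reagents that add atoms: iodomethane, CI
Why: Williamson O-methylation with a limited amount of iodomethane should take the free C8 hydroxyl only, because the C5 hydroxyl is hydrogen-bonded to the C4 carbonyl and far less nucleophilic, as is usual for 5-hydroxyflavones.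

**Step 8**
Reactants: 11 5-hydroxy-7,8-dimethoxy-4-oxo-2-(3,4,5-trimethoxyphenyl)-4H-chromen-3-yl benzoate
Product: 12 3,5-dihydroxy-7,8-dimethoxy-2-(3,4,5-trimethoxyphenyl)-4H-chromen-4-one (3,5-dihydroxy-7,8,3',4',5'-pentamethoxyflavone)
Conditions: K2CO3 (cat.), MeOH/THF 1:1, rt, Ar
Reagents that add atoms: none
Why: Base-catalysed transesterification (methanolysis) of the activated enol benzoate at C3 should release the flavonol, while the aryl methyl ethers are inert and exclusion of air protects the 3-hydroxyflavone.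

**Compound list**
1 | methoxyhydroquinone (2-methoxybenzene-1,4-diol) | COc1cc(O)ccc1O | starting material
2 | 1-(2,5-dihydroxy-4-methoxyphenyl)ethanone | CC(=O)c1cc(O)c(OC)cc1O | intermediate
3 | 1-[2,5-bis(benzyloxy)-4-methoxyphenyl]ethanone | CC(=O)c1cc(OCc2ccccc2)c(OC)cc1OCc1ccccc1 | intermediate
4 | methyl 3,4,5-trimethoxybenzoate | COC(=O)c1cc(OC)c(OC)c(OC)c1 | starting material
5 | 1-[2,5-bis(benzyloxy)-4-methoxyphenyl]-3-(3,4,5-trimethoxyphenyl)propane-1,3-dione | COc1cc(OCc2ccccc2)c(C(=O)CC(=O)c2cc(OC)c(OC)c(OC)c2)cc1OCc1ccccc1 | intermediate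
6 | dibenzoyl peroxide | O=C(OOC(=O)c1ccccc1)c1ccccc1 | starting material
7 | 1-[2,5-bis(benzyloxy)-4-methoxyphenyl]-1,3-dioxo-3-(3,4,5-trimethoxyphenyl)propan-2-yl benzoate (racemic) | COc1cc(OCc2ccccc2)c(C(=O)C(OC(=O)c2ccccc2)C(=O)c2cc(OC)c(OC)c(OC)c2)cc1OCc1ccccc1 | intermediate
8 | 1-(2,5-dihydroxy-4-methoxyphenyl)-1,3-dioxo-3-(3,4,5-trimethoxyphenyl)propan-2-yl benzoate (racemic) | COc1cc(O)c(C(=O)C(OC(=O)c2ccccc2)C(=O)c2cc(OC)c(OC)c(OC)c2)cc1O | intermediate
9 | 1-(4-methoxy-3,6-dioxocyclohexa-1,4-dien-1-yl)-1,3-dioxo-3-(3,4,5-trimethoxyphenyl)propan-2-yl benzoate (acylquinone, racemic, not isolated) | COC1=CC(=O)C(C(=O)C(OC(=O)c2ccccc2)C(=O)c2cc(OC)c(OC)c(OC)c2)=CC1=O | intermediate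
10 | 5,8-dihydroxy-7-methoxy-4-oxo-2-(3,4,5-trimethoxyphenyl)-4H-chromen-3-yl benzoate | COc1cc(O)c2c(=O)c(OC(=O)c3ccccc3)c(-c3cc(OC)c(OC)c(OC)c3)oc2c1O | intermediate
11 | 5-hydroxy-7,8-dimethoxy-4-oxo-2-(3,4,5-trimethoxyphenyl)-4H-chromen-3-yl benzoate | COc1cc(O)c2c(=O)c(OC(=O)c3ccccc3)c(-c3cc(OC)c(OC)c(OC)c3)oc2c1OC | intermediate
12 | 3,5-dihydroxy-7,8-dimethoxy-2-(3,4,5-trimethoxyphenyl)-4H-chromen-4-one | COc1cc(-c2oc3c(OC)c(OC)cc(O)c3c(=O)c2O)cc(OC)c1OC | target

Total step count: 8
Longest linear sequence: 8 steps (1 to 12)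

**Steps most likely to fail**

Step 6. The acylquinone may be consumed by addition of water, by intermolecular Michael addition or by redox exchange before the enol oxygen closes the ring, or the hydroquinone may cyclodehydrate through its C5 hydroxyl before it is oxidised. The fallback uses known chemistry in which the O1–C8a bond is bought and not made. It sets out from ester 4 and comes back at target 12, so that steps 7 and 8 are not needed.
- Ester 4 is condensed (NaH, THF, reflux) with commercial 1-(2-hydroxy-3,4,6-trimethoxyphenyl)ethanone F1 to give 1-(2-hydroxy-3,4,6-trimethoxyphenyl)-3-(3,4,5-trimethoxyphenyl)propane-1,3-dione F2.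
- Acid cyclodehydration (cat. H2SO4, AcOH, 100 °C) should give 5,7,8-trimethoxy-2-(3,4,5-trimethoxyphenyl)-4H-chromen-4-one F3.
- Epoxidation with dimethyldioxirane (acetone/CH2Cl2, 0 °C) should give racemic 2,3-epoxy-5,7,8-trimethoxy-2-(3,4,5-trimethoxyphenyl)chroman-4-one F4.
- Catalytic TsOH should open the epoxide to 3-hydroxy-5,7,8-trimethoxy-2-(3,4,5-trimethoxyphenyl)-4H-chromen-4-one F5.
- Chelation-directed cleavage of the C5 methyl ether peri to the carbonyl (AlCl3, MeCN, 60 °C) should then give 12.

Step 5. Over-reduction on the catalyst (loss of the benzoyloxy group or ketone reduction) may occur, or the liberated ortho-hydroxy diketone may cyclodehydrate or air-oxidise before the electrolysis. The fallback never passes the free hydroquinone. It sets out from acetophenone 2 and comes back at acylquinone 9.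
- Exhaustive methylation of 2 (MeI, K2CO3, acetone, reflux) gives 1-(2,4,5-trimethoxyphenyl)ethanone F6.
- Claisen condensation with 4 as in step 3 gives 1-(2,4,5-trimethoxyphenyl)-3-(3,4,5-trimethoxyphenyl)propane-1,3-dione F7.
- Benzoyloxylation with 6 as in step 4 gives 1,3-dioxo-1-(2,4,5-trimethoxyphenyl)-3-(3,4,5-trimethoxyphenyl)propan-2-yl benzoate F8.
- Oxidative demethylation of the para-dimethoxy pair with (NH4)2Ce(NO3)6 in MeCN/H2O at 0 °C should give 9 directly.
- 9 is then taken up in the buffered medium of step 6 without current and should close to 10.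

Step 4. The stabilised, hindered diaryl diketone enolate may react slowly with the peroxide, so that peroxide homolysis, O-acylation or a second benzoyloxylation compete. The fallback forms the C3–O bond by carbenoid O–H insertion. It sets out from diketone 5 and comes back at benzoate 7.
- Diazo transfer to 5 (4-acetamidobenzenesulfonyl azide, Et3N, MeCN, rt) gives 1-[2,5-bis(benzyloxy)-4-methoxyphenyl]-2-diazo-3-(3,4,5-trimethoxyphenyl)propane-1,3-dione F9.
- Rh2(OAc)4-catalysed O–H insertion of the derived carbenoid into benzoic acid (CH2Cl2, rt to 40 °C) should give 7.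

**Further compounds**
F1 | step 6 | 1-(2-hydroxy-3,4,6-trimethoxyphenyl)ethanone | CC(=O)c1c(O)c(OC)c(OC)cc1OC
F2 | step 6 | 1-(2-hydroxy-3,4,6-trimethoxyphenyl)-3-(3,4,5-trimethoxyphenyl)propane-1,3-dione | COc1cc(OC)c(C(=O)CC(=O)c2cc(OC)c(OC)c(OC)c2)c(O)c1OC
F3 | step 6 | 5,7,8-trimethoxy-2-(3,4,5-trimethoxyphenyl)-4H-chromen-4-one | COc1cc(OC)c2c(=O)cc(-c3cc(OC)c(OC)c(OC)c3)oc2c1OC
F4 | step 6 | 2,3-epoxy-5,7,8-trimethoxy-2-(3,4,5-trimethoxyphenyl)chroman-4-one (racemic) | COc1cc(OC)c2C(=O)C3OC3(c4cc(OC)c(OC)c(OC)c4)Oc2c1OC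
F5 | step 6 | 3-hydroxy-5,7,8-trimethoxy-2-(3,4,5-trimethoxyphenyl)-4H-chromen-4-one | COc1cc(OC)c2c(=O)c(O)c(-c3cc(OC)c(OC)c(OC)c3)oc2c1OC
F6 | step 5 | 1-(2,4,5-trimethoxyphenyl)ethanone | CC(=O)c1cc(OC)c(OC)cc1OC
F7 | step 5 | 1-(2,4,5-trimethoxyphenyl)-3-(3,4,5-trimethoxyphenyl)propane-1,3-dione | COc1cc(OC)c(C(=O)CC(=O)c2cc(OC)c(OC)c(OC)c2)cc1OC
F8 | step 5 | 1,3-dioxo-1-(2,4,5-trimethoxyphenyl)-3-(3,4,5-trimethoxyphenyl)propan-2-yl benzoate (racemic) | COc1cc(OC)c(C(=O)C(OC(=O)c2ccccc2)C(=O)c2cc(OC)c(OC)c(OC)c2)cc1OC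
F9 | step 4 | 1-[2,5-bis(benzyloxy)-4-methoxyphenyl]-2-diazo-3-(3,4,5-trimethoxyphenyl)propane-1,3-dione | COc1cc(OCc2ccccc2)c(C(=O)C(=[N+]=[N-])C(=O)c2cc(OC)c(OC)c(OC)c2)cc1OCc1ccccc1
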